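Follow one molecule of starting material: it leaves either with dissolved gas as target or with target as side product. Its odds at this fork, the selectivity, go as dissolved gas against target.

the same everywhere: gas phase 58 mM (held)

| run | starting material | remark | time |
|---|---|---|---|
| south-west | 0.55 M | run made earlier |  |
| south-east | 2.2 M | run made earlier |  |
| flask | 1.1 M |  | 4.0 h |

- south-west (time / h: target / %): 0.333: 63.1; 0.500: 77.9; 0.833: 93.9; 1.33: 97.4; 2.50: 97.4; 4.00: 97.8
- south-east (time / h: target / %): 0.667: 51.9; 1.33: 80.1; 2.00: 82.0; 2.50: 82.5; 3.00: 83.2; 4.00: 82.3

(readings scatter by 1 percentage point)

- in percentages every species weighs as the starting material in it: one side product counts as two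
- at the start none of the gas is dissolved
- on the list of suspects stand: gas phase <-> dissolved gas; starting material + dissolved gas -> target; starting material + target -> side product; dissolved gas -> decomposed reagent

1. the target standing at 4.0 h, as a percentage of the starting material charged
2. the change that raises the amount of target at 4.0 h, in percent of the starting material charged most ("none" if none brings more than 2 percentage points) (elm / oak / none)
3. amount of target at 4.0 h, in percent of the starting material charged, after elm

- elm: doubling the saturation concentration of gas phase, all else as stated
- oak: doubling the transfer coefficient of the gas phase, all else as stated

Read both tables from their tails. South-west target stands flat from 1.33 h and south-east target from 2.00 h, so I take what is missing there as the fraction of the charge lost to side product: 2.47% south-west and 17.5% south-east.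

Set these columns against each other: the charge rose by a factor of 4.00, the lost fraction by 7.09. The lost fraction therefore goes as the charge raised to 1.41, the loss order, a reading that carries the scatter.

My reckoning for the flask, at twice the south-west charge, is a loss of 6.57%, so target 93.4%. Elm doubles the dissolved gas at the fork, which should cut the loss to half and give target 96.7%, a gain of 3.3 percentage points. Oak leaves the saturation as it stands, and my reckoning gives no size for its lift of the dissolved gas, so I choose elm on the gain I can reckon.

The forecast gives 93.8%, elm and 96.9%: “Elm is best, with a gain of about 3 points”. Its target stands slightly above mine.

The flask gives 92.5%. Elm gains 3.5 points and oak 1.5 points, so the choice is elm, with 96.0% after it.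

    gas phase ⇌ dissolved gas, rate k1*(csat - [dissolved gas]) (kL = 0.0124 s⁻¹)
    starting material + dissolved gas → target (k = 0.0256 L mol⁻¹ s⁻¹)
    starting material + target → side product (k = 6.21 × 10⁻⁵ L mol⁻¹ s⁻¹)
    dissolved gas → decomposed reagent (k = 2.24 × 10⁻⁴ s⁻¹)

With starting material + target → side product taken away, flask target rises from 92.5% to 100%. The flask holds 7.48% side product at 4.00 h, against my 6.57%, and elm brings that loss to about half. For the neighbour flask at 0.44 M, the loss order 1.41 gives a loss of 1.80%, so target 98.2%. The computed neighbour holds 97.6% target and 2.39% side product.

(The numbers in the tables come from a simulation with made-up constants; scatter was added.)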